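The runs were computed with constants of no real substance; scatter was added.

No rate constant of this flask is given, so you read a time off the runs instead.

| flask | Xa | Xb | Xp | time |
|---|---|---|---|---|
| oak | 0.0800 M | 0.0880 M |  |  |
| elm | 0.0400 M | 0.0480 M |  |  |
| cedar | 0.0800 M | 0.0880 M | 0.0400 M |  |
| maple | 0.0800 M | 0.260 M |  |  |
| larch | 0.0400 M | 0.0440 M |  | 25 h |

- oak run (time / h: [Xp] / M): 3.1: 0.0125; 6.2: 0.0209; 9.4: 0.0283; 12: 0.0345; 16: 0.0377; 19: 0.0404; 22: 0.0411; 25: 0.0401
- elm run (time / h: [Xp] / M): 3.1: 0.0050; 6.2: 0.0076; 9.4: 0.0087; 12: 0.0088; 16: 0.0105; 19: 0.0127; 22: 0.0134; 25: 0.0129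
- cedar run (time / h: [Xp] / M): 3.1: 0.0636; 6.2: 0.0750; 9.4: 0.0833; 12: 0.0851; 16: 0.0913; 19: 0.0902; 22: 0.0899; 25: 0.0938
- maple run (time / h: [Xp] / M): 3.1: 0.0267; 6.2: 0.0478; 9.4: 0.0609; 12: 0.0669; 16: 0.0711; 19: 0.0740; 22: 0.0740; 25: 0.0753

(each reading ± 0.001 M)

- reaction order in [Xa] at the outset, round the charge of the oak run, defined at two percent of the Xa turned into Xp (one fixed amount of Xp, the same in the runs compared)
- reaction order in [Xb] at the outset, round the charge of the oak run, defined at two percent of the Xa turned into Xp
- Xp in the larch run at 25 h, as a share of the Xa charged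

- Overall: Xa + Xb -> Xp.
- Constant volume, constant temperature.
- "The second partner" is Xb.
- An order is taken over about fifteen percent of the charge, up and down.

1. Raise Xb, oak to maple. By hand, a rate first order in Xb grows 2.95 times. The first reading grows 2.14 times, which reads as an average order of 0.701 between those two charges of Xb. The last maple reading stands at nearly all of the Xa charged, so Xa is the limiting reagent there.

2. Lower the charge, oak to elm. By hand, a rate first order in both Xa and Xb turns a lower share of a lower charge in the same time. The last elm reading stands at 32.2% of its Xa and the last oak reading at 50.1% of its Xa, so the elm share is lower.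

3. Add Xp, oak to cedar. By hand, added Xp changes nothing in a rate that holds no Xp. The cedar run gains 0.0236 M by its first reading, twice the oak gain.

4. Join the two ends. The opening rate is the first reading of Xp made, over its time. In the elm run, the opening rate 0.00161 M h⁻¹ and the last reading 0.0129 M give 8.00 h. This working time is the Xp made by the last reading, divided by the opening rate. The oak run gives 9.94 h, the maple run 8.74 h and the cedar run 7.07 h.

5. Reckon larch from elm, its neighbour. With the average order from step 1, the lower Xb of the larch run gives a reckoned opening rate of 0.00152 M h⁻¹. Times the elm working time, that is 0.0121 M, or 30.3% of the Xa charged.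

6. The forecast gives an order of 0.8 in Xa, an order of 0.7 in Xb and 31% for the larch run, a share higher than this reckoning. Its ground is “Larch is close to elm, with slightly less Xb”.

7. The flask gives an order of 0.82 in Xa, an order of 0.79 in Xb and 31.7% for the larch run, and the forecast stands within the margin on each.

    Xa + Xb ⇌ Xi, settled at all times (7.230 L mol⁻¹)
    Xi → Xp (0.1642 h⁻¹)
    Xa + Xb + Xp → 2 Xp (33.70 L² mol⁻² h⁻¹)
    Xb → G (0.09288 h⁻¹)

In the larch run, 31.7% of the Xa is 0.0127 M of Xp, so at the reckoned opening rate its working time is 8.36 h. In the maple run, the last reading over the rate of 0.0081 M h⁻¹, taken where two percent of the oak Xa have turned, gives 9.33 h. The larch working time is held short in part by the reaction of Xb to G. Without that reaction the larch run reaches 58.4% at 25 h instead of 31.7%, a working time of 15.4 h at the same reckoned opening rate.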